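## Analysis of the target

Target 22 is a single six-membered carbocycle (ring A) cis-fused to an oxirane, a 7-oxabicyclo[4.1.0]heptan-2-one, numbered here as C1 (ring ketone), C2 (methyl-bearing oxirane carbon), C3 (oxirane CH), C4 (methylene), C5 (side-chain carbon) and C6 (tigloyloxy carbon), with the chain C7 (carrying the exo-methylene), C8 (ketone), C9=C10 (E) and C11 (tertiary carbinol). The four stereocentres C2, C3, C5 and C6 are (1S,3S,4S,6S) in the bicyclic name; the oxirane oxygen is cis to the C5 side chain and the C6 tiglate is trans to both. The sensitive groups are the α,β-epoxy ketone, the epimerisable α-acyloxy ketone at C6, the cross-conjugated dienone whose exo-methylene terminus is a strong Michael acceptor, and the tertiary allylic alcohol. The first difficulty is that ring A carries oxygen on C1, C2, C3 and C6 with fixed relative configuration, and that the C1 and C6 oxygens, at different oxidation levels, must be told apart. The second is that the dienone tolerates neither enolate chemistry nor strong nucleophiles and therefore has to be made last. The plan rests on one feature: once the oxirane is read as a former C2=C3 alkene, ring A is a 2-methylcyclohex-2-enone whose only carbon branch sits at C5. That pattern is the retron of a Michael–aldol annulation in which a β-keto ester supplies C1, C2, C6 and the C2 methyl, and an enal supplies C3, C4, C5 and, as a carboxyl group, C7.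

## Retrosynthetic reasoning

**C7–C8 and C8–C9.** Target 22 is cut on both sides of the C8 carbonyl, giving vinyl triflate 19, alkenylstannane 21 and a one-carbon carbonyl unit joined by a carbonylative Stille coupling. The cut is made here because the dienone is the most reactive part of the molecule, and this coupling forms it under neutral conditions as the last step. Stannane 21 comes from alkyne 20 by hydrostannylation.

**C6–O ester bond.** Tiglate 19 goes back to α-hydroxy ketone 16 and tiglic acid 17. Acylation is placed after all organometallic steps so that the unsaturated ester never meets a Grignard reagent or a strong base.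

**C6–O bond.** Hydroxy ketone 16 goes back to epoxy ketone 15 by enolate hydroxylation. In 15, C2 is quaternary, so C6 is the only enolisable position and the regiochemistry is unambiguous. The C5 substituent next to C6 should steer the oxidant to the opposite face, which gives the trans arrangement required. Oxygenating C6 earlier, at the enone stage, was considered. It would put two secondary carbinols side by side once C1 is reduced and would need two orthogonal protecting groups. Leaving C6 as a methylene until C1 is a ketone again differentiates the two oxygens by timing alone.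

**C1 oxidation level and the oxirane.** Epoxy ketone 15 goes back through epoxy alcohol 14 to allylic alcohol 13. A nucleophilic epoxidation of the enone would be expected to enter anti to the C5 substituent, the wrong face. A C1 hydroxyl cis to C5 instead delivers the oxygen syn to itself, hence cis to C5, and is then oxidised back to the ketone. The oxirane is introduced only after the side-chain handle is finished, so that it never meets a Grignard reagent or an amide base.

**Side-chain handle.** Vinyl triflate 13 goes back through silyl ether 12 to methyl ketone 11, Weinreb amide 10 and ester 9. The C7 carboxyl becomes an acetyl group, whose kinetic methyl-side enolate gives the 1-substituted vinyl triflate. The C1 carbinol is carried as a triethylsilyl ether (9, from alcohol 8) through these basic steps. It thus serves three purposes: it masks the ketone, later directs the epoxidation, and is finally re-oxidised.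

**C1 carbinol.** Alcohol 8 comes from enone 7 by Luche reduction, which should give the equatorial alcohol cis to C5.

**Ring A.** Enone 7 is the decarboxylation product of keto diester 5, by way of keto acid 6. Diester 5 is cut at C5–C6 and C2=C3 into tert-butyl 3-oxopentanoate 1 and ethyl (E)-4-oxobut-2-enoate 2, by way of Michael adduct 3 and aldol 4. Both partners are commercial. The cut builds the ring, the C2 methyl, the C2=C3 alkene, the C1 ketone and the C5 stereocentre in one catalytic operation, and places a carboxyl exactly where C7 is needed. The forward reaction must add the β-keto ester at the ester-bearing carbon of the enal with control of the C5 configuration, and must close the ring through C2.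

## Alternatives that were turned down

Alternative 1: The C1–O bond is traced back to the C7 carboxyl group. Treating (1R)-4-methylcyclohex-3-ene-1-carboxylic acid A1 with I2 and NaHCO3 would close the carboxylate onto C1 while iodine adds to C2, giving the bridged iodolactone (1R,4R,5R)-4-iodo-4-methyl-6-oxabicyclo[3.2.1]octan-7-one A2. In iodolactone A2 the C1 oxygen is necessarily cis to C7 and the iodide on C2 is trans to it.
- For: in A2 the cis C1–O/C5 relationship is enforced by the bicycle rather than by the facial preference of a hydride, so on this point the alternative is stronger than the reduction of 7 to 8. The lactone of A2 also protects the C1 oxygen and C7 together.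
- Against: acid A1 must first be secured as a single enantiomer (auxiliary-controlled cycloaddition or resolution). The step from A1 to A2 builds neither a carbon–carbon bond nor the carbocycle. The tertiary iodide of A2 must then be eliminated regioselectively toward C3 rather than toward the methyl group. C6, the one-carbon bridge of A2, still has to be oxygenated late, exactly as in the chosen route.
- Comparison: the chosen route makes the ring, the C5 centre and the enone from commercial acyclic materials in one catalytic step, and reaches the cis alcohol 8 two steps later. What it offers in place of the enforced cis relationship of A2 is a carvone-type reduction with a well-understood facial preference.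

Alternative 2: The C1–C2 bond is cut. Diethyl L-malate A3 would be elaborated to the open-chain aldehyde ethyl (2R,4Z)-5-iodo-2-{(1S)-1-[(4-methoxyphenyl)methoxy]-2-oxoethyl}hex-4-enoate A4. CrCl2 with catalytic NiCl2 would then join the alkenyl iodide carbon C2 of A4 to its aldehyde carbon C1 (a Nozaki–Hiyama–Kishi ring closure), giving the cyclohexenol ethyl (1R,5S,6S)-5-hydroxy-6-[(4-methoxyphenyl)methoxy]-4-methylcyclohex-3-ene-1-carboxylate A5.
- For: in cyclohexenol A5 the C6 oxygen and its configuration come from malate A3, and C5 is set trans to it by alkylation. The C1 and C6 oxygens of A5 are differentiated from the start, so no late enolate oxidation of an epoxy ketone is needed. On these points the alternative is stronger than the chosen route.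
- Against: aldehyde A4 needs a long linear sequence from A3 (diastereoselective alkylation with a Z-iodoalkene arm, protection, reduction of one of two esters to an epimerisable α-alkoxy aldehyde). The β-alkoxy ester can eliminate. The ring closure to A5 uses stoichiometric CrCl2, and its selectivity at C1 is not assured.
- Comparison: the chosen route reaches a ring with the same C5 handle in two steps and uses a catalytic asymmetric step. It pays for this with the late C6 hydroxylation, which A5 avoids.

Alternative 3: The C1–C6 and C4–C5 bonds are cut. The siloxydiene tert-butyl(dimethyl){[(1E)-2-methylbuta-1,3-dien-1-yl]oxy}silane A6 and the dienophile ethyl (2E)-4-oxopent-2-enoate A7 would combine in a Diels–Alder reaction under a chiral oxazaborolidinium Lewis acid. The adduct would be ethyl (1R,5S,6S)-6-acetyl-5-[(tert-butyldimethylsilyl)oxy]-4-methylcyclohex-3-ene-1-carboxylate A8, whose acetyl group would later become the C6 oxygen by Baeyer–Villiger oxidation.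
- For: three ring stereocentres (C1, C5, C6) arise together in adduct A8, more than the single centre set in the chosen key step. The C6 oxygen would arrive with retention and without enolate chemistry.
- Against: the endo rule puts the C1 oxygen of A8 cis to the C6 substituent, hence trans to C5. That is the wrong face for directing the oxirane, so C1 would need inversion or an oxidation–reduction cycle. Regiochemistry depends on which of the two carbonyl groups of A7 the Lewis acid binds, and diene A6 is acid-sensitive. The peracid step competes with undirected epoxidation of the electron-rich C2=C3 alkene. Both oxygens are present early and need orthogonal protection.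
- Comparison: the chosen route sets only C5 in its key step, but every later centre is relayed from C5 in the sense actually required, whereas A8 carries one centre that has to be corrected.

Key step: step 1

Remark: the (S) hand of the catalyst is assigned from the usual shielding model for iminium ions of diarylprolinol silyl ethers (E,s-trans iminium, attack anti to the diphenyl(silyloxy)methyl group); compounds 1, 2, 17 and 20 are taken as purchased.

## Route

Step 1
Reactants: 1 tert-butyl 3-oxopentanoate; 2 ethyl (2E)-4-oxobut-2-enoate
Product: 5 1-tert-butyl 6-ethyl (6R)-3-methyl-2-oxocyclohex-3-ene-1,6-dicarboxylate, via Michael adduct 3 (not isolated), via aldol 4 (not isolated)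
Conditions: (S)-α,α-diphenylprolinol trimethylsilyl ether (10 mol %), PhCO2H (10 mol %), toluene, 0 °C to rt; then p-TsOH·H2O (20 mol %), 40 °C
Reagents that add atoms: none
Why: The amine condenses with 2 to an E-configured, s-trans iminium ion; the enol of 1 adds through C6 to the iminium β-carbon C5, and hydrolysis of the resulting enamine releases the catalyst and adduct 3. Under the acid added next, the ketone enolises toward C2 and attacks the aldehyde carbon C3 in a 6-(enolendo)-exo-trig aldol closure to 4, whose dehydration should give the conjugated C2=C3 enone 5. The closest known reaction type is the secondary-amine-catalysed Michael–aldol condensation of β-keto esters with enals to 5-substituted cyclohex-2-enones. The only lasting new stereocentre, C5, is set in the Michael step: the diphenyl(silyloxy)methyl group blocks one face of the iminium ion and the nucleophile enters anti to it, which for the (S)-catalyst should give the 6R ester. C6 of 5 is a labile β-keto ester centre and is erased in step 2. Two regioselectivities are needed: addition must occur at the ester-bearing carbon (β to the iminium, not β to the ester), which the much greater electrophilicity of the iminium ion secures; and the aldol must use C2 rather than the more acidic C6, which ring size secures because only C2 gives a six-membered ring.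

Step 2
Reactants: 5 1-tert-butyl 6-ethyl (6R)-3-methyl-2-oxocyclohex-3-ene-1,6-dicarboxylate
Product: 7 ethyl (1R)-4-methyl-5-oxocyclohex-3-ene-1-carboxylate, via β-keto acid 6 (not isolated)
Conditions: p-TsOH·H2O (20 mol %), toluene, 80 °C
Reagents that add atoms: none
Why: Acid-catalysed loss of isobutene from the tert-butyl ester gives β-keto acid 6, which decarboxylates through the usual cyclic transition state; the ethyl ester is inert in anhydrous toluene and C5 is not touched.

Step 3
Reactants: 7 ethyl (1R)-4-methyl-5-oxocyclohex-3-ene-1-carboxylate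
Product: 8 ethyl (1R,5R)-5-hydroxy-4-methylcyclohex-3-ene-1-carboxylate
Conditions: NaBH4, CeCl3·7H2O, MeOH, −78 °C
Reagents that add atoms: none
Why: Luche reduction is 1,2-selective for the enone and leaves the ester alone; hydride should enter axially on the half-chair with the C5 ester equatorial, giving the equatorial C1 alcohol cis to the C5 substituent, as in the reduction of carvone to cis-carveol.

Step 4
Reactants: 8 ethyl (1R,5R)-5-hydroxy-4-methylcyclohex-3-ene-1-carboxylate
Product: 9 ethyl (1R,5R)-4-methyl-5-[(triethylsilyl)oxy]cyclohex-3-ene-1-carboxylate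
Conditions: Et3SiCl, imidazole, CH2Cl2, 0 °C to rt
Reagents that add atoms: chlorotriethylsilane, CC[Si](Cl)(CC)CC
Why: Standard silylation of a secondary alcohol; the silyl ether masks the C1 carbinol against the organomagnesium and amide bases of steps 5 to 7 and prevents lactonisation onto C7.

Step 5
Reactants: 9 ethyl (1R,5R)-4-methyl-5-[(triethylsilyl)oxy]cyclohex-3-ene-1-carboxylate
Product: 10 (1R,5R)-N-methoxy-N,4-dimethyl-5-[(triethylsilyl)oxy]cyclohex-3-ene-1-carboxamide
Conditions: MeNH(OMe)·HCl, i-PrMgCl, THF, −20 to 0 °C
Reagents that add atoms: N,O-dimethylhydroxylamine hydrochloride, CNOC.Cl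
Why: Aminolysis of the ester by the magnesium amide (Weinreb amide formation) at low temperature; enolisation at C5 is slow under these conditions and the cis-1,3 arrangement is in any case the more stable one.

Step 6
Reactants: 10 (1R,5R)-N-methoxy-N,4-dimethyl-5-[(triethylsilyl)oxy]cyclohex-3-ene-1-carboxamide
Product: 11 1-[(1R,5R)-4-methyl-5-[(triethylsilyl)oxy]cyclohex-3-en-1-yl]ethan-1-one
Conditions: MeMgBr, THF, 0 °C
Reagents that add atoms: methylmagnesium bromide, C[Mg]Br
Why: Weinreb ketone synthesis; the chelated tetrahedral adduct persists until work-up, so only one methyl group is added.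

Step 7
Reactants: 11 1-[(1R,5R)-4-methyl-5-[(triethylsilyl)oxy]cyclohex-3-en-1-yl]ethan-1-one
Product: 12 1-[(1R,5R)-4-methyl-5-[(triethylsilyl)oxy]cyclohex-3-en-1-yl]ethenyl trifluoromethanesulfonate
Conditions: KN(SiMe3)2, THF, −78 °C (ketone added to base); then N-(5-chloro-2-pyridyl)triflimide, −78 °C; aq. NH4Cl
Reagents that add atoms: N-(5-chloropyridin-2-yl)-1,1,1-trifluoro-N-(trifluoromethanesulfonyl)methanesulfonamide, O=S(=O)(N(c1ccc(Cl)cn1)S(=O)(=O)C(F)(F)F)C(F)(F)F
Why: Kinetic deprotonation of a methyl ketone by the bulky amide at −78 °C occurs at the methyl group rather than at the C5 methine, and O-sulfonylation of that enolate should give the 1-substituted vinyl triflate (enol triflate formation); adding the ketone to the base avoids enolate equilibration.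

Step 8
Reactants: 12 1-[(1R,5R)-4-methyl-5-[(triethylsilyl)oxy]cyclohex-3-en-1-yl]ethenyl trifluoromethanesulfonate
Product: 13 1-[(1R,5R)-5-hydroxy-4-methylcyclohex-3-en-1-yl]ethenyl trifluoromethanesulfonate
Conditions: HF·pyridine, pyridine, THF, 0 °C
Reagents that add atoms: none
Why: Buffered fluoride cleaves the triethylsilyl ether; the vinyl triflate and the ring alkene are stable to these conditions, which avoid the basic fluoride sources that can attack sulfonates.

Step 9
Reactants: 13 1-[(1R,5R)-5-hydroxy-4-methylcyclohex-3-en-1-yl]ethenyl trifluoromethanesulfonate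
Product: 14 1-[(1S,3S,5R,6R)-5-hydroxy-6-methyl-7-oxabicyclo[4.1.0]heptan-3-yl]ethenyl trifluoromethanesulfonate
Conditions: VO(acac)2 (5 mol %), t-BuOOH, CH2Cl2, 0 °C to rt
Reagents that add atoms: tert-butyl hydroperoxide, CC(C)(C)OO
Why: Hydroxyl-directed epoxidation: the vanadate ester of the C1 alcohol delivers the peroxide oxygen to the same face of C2=C3, so the oxirane should form syn to the C1 hydroxyl and hence cis to the C5 substituent, which fixes C2 and C3. The electron-poor, undirected vinyl triflate alkene is not oxidised.

Step 10
Reactants: 14 1-[(1S,3S,5R,6R)-5-hydroxy-6-methyl-7-oxabicyclo[4.1.0]heptan-3-yl]ethenyl trifluoromethanesulfonate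
Product: 15 1-[(1S,3R,6S)-6-methyl-5-oxo-7-oxabicyclo[4.1.0]heptan-3-yl]ethenyl trifluoromethanesulfonate
Conditions: Dess–Martin periodinane, pyridine, CH2Cl2, 0 °C to rt
Reagents that add atoms: none
Why: Dess–Martin oxidation under pyridine buffering converts the epoxy alcohol to the α,β-epoxy ketone without opening the oxirane or touching the triflate.

Step 11
Reactants: 15 1-[(1S,3R,6S)-6-methyl-5-oxo-7-oxabicyclo[4.1.0]heptan-3-yl]ethenyl trifluoromethanesulfonate
Product: 16 1-[(1S,3R,4S,6S)-4-hydroxy-6-methyl-5-oxo-7-oxabicyclo[4.1.0]heptan-3-yl]ethenyl trifluoromethanesulfonate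
Conditions: NaN(SiMe3)2 (1.05 equiv), THF, −78 °C; then 3-phenyl-2-(phenylsulfonyl)oxaziridine, −78 °C; aq. NH4Cl
Reagents that add atoms: 3-phenyl-2-(phenylsulfonyl)oxaziridine, O=S(=O)(N1OC1c1ccccc1)c1ccccc1
Why: C6 is the only enolisable position of 15 (C2 is quaternary), so a single enolate forms, and a hexamethyldisilazide at −78 °C is not basic enough to eliminate the vinyl triflate. Oxygen transfer from the oxaziridine (enolate hydroxylation) should occur anti to the adjacent C5 substituent, giving the trans C5/C6 arrangement, which is also the more stable diequatorial one.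

Step 12
Reactants: 16 1-[(1S,3R,4S,6S)-4-hydroxy-6-methyl-5-oxo-7-oxabicyclo[4.1.0]heptan-3-yl]ethenyl trifluoromethanesulfonate; 17 tiglic acid ((2E)-2-methylbut-2-enoic acid)
Product: 19 (1S,3S,4R,6S)-1-methyl-2-oxo-4-{1-[(trifluoromethanesulfonyl)oxy]ethenyl}-7-oxabicyclo[4.1.0]heptan-3-yl (2E)-2-methylbut-2-enoate, via mixed anhydride 18 (not isolated)
Conditions: 17, 2,4,6-Cl3C6H2COCl, Et3N, toluene, rt; then 16, DMAP, rt
Reagents that add atoms: none
Why: Yamaguchi esterification: mixed anhydride 18 is attacked by DMAP at the less hindered tigloyl carbonyl, and the acylpyridinium ion acylates the hindered α-hydroxy ketone. The E alkene of the tiglate is the stable geometry, and C6, if it epimerised, would return to the trans isomer.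

Step 13
Reactants: 20 2-methylbut-3-yn-2-ol
Product: 21 (3E)-2-methyl-4-(tributylstannyl)but-3-en-2-ol
Conditions: Bu3SnH, PdCl2(PPh3)2 (2 mol %), THF, 0 °C to rt
Reagents that add atoms: tributylstannane, CCCC[SnH](CCCC)CCCC
Why: Palladium-catalysed syn hydrostannylation of a terminal alkyne with a tertiary propargylic alcohol places tin on the terminal carbon for steric reasons and should give the (E)-alkenylstannane.

Step 14
Reactants: 19 (1S,3S,4R,6S)-1-methyl-2-oxo-4-{1-[(trifluoromethanesulfonyl)oxy]ethenyl}-7-oxabicyclo[4.1.0]heptan-3-yl (2E)-2-methylbut-2-enoate; 21 (3E)-2-methyl-4-(tributylstannyl)but-3-en-2-ol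
Product: 22 (1S,3S,4S,6S)-4-[(4E)-6-hydroxy-6-methyl-3-oxohepta-1,4-dien-2-yl]-1-methyl-2-oxo-7-oxabicyclo[4.1.0]heptan-3-yl (2E)-2-methylbut-2-enoate (CNP0263368.1)
Conditions: Pd(PPh3)4 (5 mol %), LiCl, CO (3 atm), THF, 50 °C
Reagents that add atoms: carbon monoxide, [C-]#[O+]
Why: Carbonylative Stille coupling: zerovalent palladium inserts into the C7–O triflate bond, CO insertion gives the acylpalladium (C7–C8), and transmetallation with 21 followed by reductive elimination forms C8–C9 with retention of the E geometry. The conditions are neutral, so the epoxy ketone, the tiglate and the free tertiary alcohol should survive, and the dienone is formed only in the last step.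

## Compound list

1 | tert-butyl 3-oxopentanoate | CCC(=O)CC(=O)OC(C)(C)C | starting material
2 | ethyl (2E)-4-oxobut-2-enoate | CCOC(=O)/C=C/C=O | starting material
3 | 1-tert-butyl 4-ethyl (3R)-3-(2-oxoethyl)-2-propanoylbutanedioate (Michael adduct, both C2 epimers) | CCOC(=O)[C@@H](C(C(=O)CC)C(=O)OC(C)(C)C)CC=O | intermediate
4 | 1-tert-butyl 6-ethyl (6R)-4-hydroxy-3-methyl-2-oxocyclohexane-1,6-dicarboxylate (aldol, mixture at C1, C3, C4) | CCOC(=O)[C@@H]1CC(O)C(C)C(=O)C1C(=O)OC(C)(C)C | intermediate
5 | 1-tert-butyl 6-ethyl (6R)-3-methyl-2-oxocyclohex-3-ene-1,6-dicarboxylate | CCOC(=O)[C@@H]1CC=C(C)C(=O)C1C(=O)OC(C)(C)C | intermediate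
6 | (6R)-6-(ethoxycarbonyl)-3-methyl-2-oxocyclohex-3-ene-1-carboxylic acid | CCOC(=O)[C@@H]1CC=C(C)C(=O)C1C(=O)O | intermediate
7 | ethyl (1R)-4-methyl-5-oxocyclohex-3-ene-1-carboxylate | CCOC(=O)[C@@H]1CC=C(C)C(=O)C1 | intermediate
8 | ethyl (1R,5R)-5-hydroxy-4-methylcyclohex-3-ene-1-carboxylate | CCOC(=O)[C@@H]1CC=C(C)[C@H](O)C1 | intermediate
9 | ethyl (1R,5R)-4-methyl-5-[(triethylsilyl)oxy]cyclohex-3-ene-1-carboxylate | CCOC(=O)[C@@H]1CC=C(C)[C@H](O[Si](CC)(CC)CC)C1 | intermediate
10 | (1R,5R)-N-methoxy-N,4-dimethyl-5-[(triethylsilyl)oxy]cyclohex-3-ene-1-carboxamide | CON(C)C(=O)[C@@H]1CC=C(C)[C@H](O[Si](CC)(CC)CC)C1 | intermediate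
11 | 1-[(1R,5R)-4-methyl-5-[(triethylsilyl)oxy]cyclohex-3-en-1-yl]ethan-1-one | CC(=O)[C@@H]1CC=C(C)[C@H](O[Si](CC)(CC)CC)C1 | intermediate
12 | 1-[(1R,5R)-4-methyl-5-[(triethylsilyl)oxy]cyclohex-3-en-1-yl]ethenyl trifluoromethanesulfonate | C=C(OS(=O)(=O)C(F)(F)F)[C@@H]1CC=C(C)[C@H](O[Si](CC)(CC)CC)C1 | intermediate
13 | 1-[(1R,5R)-5-hydroxy-4-methylcyclohex-3-en-1-yl]ethenyl trifluoromethanesulfonate | C=C(OS(=O)(=O)C(F)(F)F)[C@@H]1CC=C(C)[C@H](O)C1 | intermediate
14 | 1-[(1S,3S,5R,6R)-5-hydroxy-6-methyl-7-oxabicyclo[4.1.0]heptan-3-yl]ethenyl trifluoromethanesulfonate | C=C(OS(=O)(=O)C(F)(F)F)[C@@H]1C[C@@H]2O[C@]2(C)[C@H](O)C1 | intermediate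
15 | 1-[(1S,3R,6S)-6-methyl-5-oxo-7-oxabicyclo[4.1.0]heptan-3-yl]ethenyl trifluoromethanesulfonate | C=C(OS(=O)(=O)C(F)(F)F)[C@@H]1C[C@@H]2O[C@]2(C)C(=O)C1 | intermediate
16 | 1-[(1S,3R,4S,6S)-4-hydroxy-6-methyl-5-oxo-7-oxabicyclo[4.1.0]heptan-3-yl]ethenyl trifluoromethanesulfonate | C=C(OS(=O)(=O)C(F)(F)F)[C@@H]1C[C@@H]2O[C@]2(C)C(=O)[C@H]1O | intermediate
17 | tiglic acid, (2E)-2-methylbut-2-enoic acid | C/C=C(\C)C(=O)O | starting material
18 | (2E)-2-methylbut-2-enoic 2,4,6-trichlorobenzoic anhydride | C/C=C(\C)C(=O)OC(=O)c1c(Cl)cc(Cl)cc1Cl | intermediate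
19 | (1S,3S,4R,6S)-1-methyl-2-oxo-4-{1-[(trifluoromethanesulfonyl)oxy]ethenyl}-7-oxabicyclo[4.1.0]heptan-3-yl (2E)-2-methylbut-2-enoate | C=C(OS(=O)(=O)C(F)(F)F)[C@@H]1C[C@@H]2O[C@]2(C)C(=O)[C@H]1OC(=O)/C(C)=C/C | intermediate
20 | 2-methylbut-3-yn-2-ol | CC(C)(O)C#C | starting material
21 | (3E)-2-methyl-4-(tributylstannyl)but-3-en-2-ol | CC(C)(O)/C=C/[Sn](CCCC)(CCCC)CCCC | intermediate
22 | (1S,3S,4S,6S)-4-[(4E)-6-hydroxy-6-methyl-3-oxohepta-1,4-dien-2-yl]-1-methyl-2-oxo-7-oxabicyclo[4.1.0]heptan-3-yl (2E)-2-methylbut-2-enoate | C=C(C(=O)/C=C/C(C)(C)O)[C@@H]1C[C@@H]2O[C@]2(C)C(=O)[C@H]1OC(=O)/C(C)=C/C | target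

## Step count and least certain steps

Total: 14 steps. Longest linear sequence: 13 steps (steps 1 to 12 and 14); step 13 is a one-step branch.

**Step 1 (key step).** The most likely failure is erosion of enantiomeric purity. Enal 2 is electrophilic enough for a background Michael addition that bypasses the chiral iminium ion, and the addition of the stabilised β-keto ester is reversible until the ring is closed. Premature loss of the tert-butyl group under the acid is harmless, since that material converges on 7 in step 2. The fallback replaces asymmetric catalysis by resolution; it sets out from 1 and 2 and comes back at 8. The annulation is run with an achiral amine salt (pyrrolidinium acetate, then p-TsOH) to give racemic 1-tert-butyl 6-ethyl 3-methyl-2-oxocyclohex-3-ene-1,6-dicarboxylate F1. This is decarboxylated as in step 2 to racemic ethyl 4-methyl-5-oxocyclohex-3-ene-1-carboxylate F2 and reduced as in step 3 to the racemic cis alcohol, an equimolar mixture of 8 and its enantiomer ethyl (1S,5S)-5-hydroxy-4-methylcyclohex-3-ene-1-carboxylate F3. Lipase-catalysed acylation (Candida antarctica lipase B, vinyl acetate) is expected, by the usual size rule for secondary alcohols (alkene side large, methylene side medium), to acetylate the 5R alcohol. This should give ethyl (1R,5R)-5-(acetyloxy)-4-methylcyclohex-3-ene-1-carboxylate F4 and leave F3. After separation, ethanolysis (K2CO3, EtOH) returns 8.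

**Step 11.** The most likely failure is decomposition of the free sodium enolate of the epoxy ketone before it is oxidised. Possible paths are a Favorskii-type collapse through the C2–O bond, self-condensation, and capture by the sulfonimine by-product. The fallback is a Rubottom oxidation, which never accumulates a free enolate; it sets out from 15 and comes back at 16. LiN(SiMe3)2 is added to 15 in the presence of excess Me3SiCl/Et3N at −78 °C (in situ trapping) to give 1-[(1S,3R,6S)-6-methyl-5-[(trimethylsilyl)oxy]-7-oxabicyclo[4.1.0]hept-4-en-3-yl]ethenyl trifluoromethanesulfonate F5. Its electron-rich enol ether double bond is oxidised with dimethyldioxirane in acetone at low temperature, anti to the C5 substituent, and mild acid work-up releases 16.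

**Step 14.** The most likely failures are direct coupling without CO insertion, if transmetallation outruns carbonylation, palladium-induced opening of the epoxy ketone, and loss of the exo-methylene dienone by conjugate addition or oligomerisation at 50 °C. The fallback forms C7–C8 by carbonyl addition and sets the oxidation level afterwards; it sets out from 19 and comes back at 22. Cross-metathesis of 2-methylbut-3-en-2-ol with crotonaldehyde (second-generation Hoveyda–Grubbs catalyst) gives (2E)-4-hydroxy-4-methylpent-2-enal F6. A Nozaki–Hiyama–Kishi coupling of 19 with F6 (CrCl2, catalytic NiCl2, DMF, rt; aldehyde-selective in the presence of ketones and esters) should give (1S,3S,4S,6S)-4-[(4E)-3,6-dihydroxy-6-methylhepta-1,4-dien-2-yl]-1-methyl-2-oxo-7-oxabicyclo[4.1.0]heptan-3-yl (2E)-2-methylbut-2-enoate F7 as a mixture of carbinol epimers. MnO2 then oxidises the doubly allylic secondary alcohol to 22 and leaves the tertiary alcohol alone.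

**Step 7.** The most likely failure is proton transfer between ketone and enolate. The more substituted C5 enolate would then form, giving the tetrasubstituted triflate and eroding the C5 configuration. The fallback generates the terminal enolate regiospecifically; it sets out from 10 and comes back at 12. (Trimethylsilyl)methyllithium adds once to Weinreb amide 10 to give 1-[(1R,5R)-4-methyl-5-[(triethylsilyl)oxy]cyclohex-3-en-1-yl]-2-(trimethylsilyl)ethan-1-one F8. Heating in toluene shifts silicon from carbon to oxygen and should give only the terminal silyl enol ether trimethyl({1-[(1R,5R)-4-methyl-5-[(triethylsilyl)oxy]cyclohex-3-en-1-yl]ethenyl}oxy)silane F9. Methyllithium then releases the regiodefined lithium enolate, which is triflated with the reagent of step 7 to give 12.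

## Further compounds

F1 | step 1 | racemic 1-tert-butyl 6-ethyl 3-methyl-2-oxocyclohex-3-ene-1,6-dicarboxylate | CCOC(=O)C1CC=C(C)C(=O)C1C(=O)OC(C)(C)C
F2 | step 1 | racemic ethyl 4-methyl-5-oxocyclohex-3-ene-1-carboxylate | CCOC(=O)C1CC=C(C)C(=O)C1
F3 | step 1 | ethyl (1S,5S)-5-hydroxy-4-methylcyclohex-3-ene-1-carboxylate | CCOC(=O)[C@H]1CC=C(C)[C@@H](O)C1
F4 | step 1 | ethyl (1R,5R)-5-(acetyloxy)-4-methylcyclohex-3-ene-1-carboxylate | CCOC(=O)[C@@H]1CC=C(C)[C@H](OC(C)=O)C1
F5 | step 11 | 1-[(1S,3R,6S)-6-methyl-5-[(trimethylsilyl)oxy]-7-oxabicyclo[4.1.0]hept-4-en-3-yl]ethenyl trifluoromethanesulfonate | C=C(OS(=O)(=O)C(F)(F)F)[C@@H]1C[C@@H]2O[C@]2(C)C(O[Si](C)(C)C)=C1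
F6 | step 14 | (2E)-4-hydroxy-4-methylpent-2-enal | CC(C)(O)/C=C/C=O
F7 | step 14 | (1S,3S,4S,6S)-4-[(4E)-3,6-dihydroxy-6-methylhepta-1,4-dien-2-yl]-1-methyl-2-oxo-7-oxabicyclo[4.1.0]heptan-3-yl (2E)-2-methylbut-2-enoate (both carbinol epimers) | C=C(C(O)/C=C/C(C)(C)O)[C@@H]1C[C@@H]2O[C@]2(C)C(=O)[C@H]1OC(=O)/C(C)=C/C
F8 | step 7 | 1-[(1R,5R)-4-methyl-5-[(triethylsilyl)oxy]cyclohex-3-en-1-yl]-2-(trimethylsilyl)ethan-1-one | C[Si](C)(C)CC(=O)[C@@H]1CC=C(C)[C@H](O[Si](CC)(CC)CC)C1
F9 | step 7 | trimethyl({1-[(1R,5R)-4-methyl-5-[(triethylsilyl)oxy]cyclohex-3-en-1-yl]ethenyl}oxy)silane | C=C(O[Si](C)(C)C)[C@@H]1CC=C(C)[C@H](O[Si](CC)(CC)CC)C1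
A1 | alternative 1 | (1R)-4-methylcyclohex-3-ene-1-carboxylic acid | OC(=O)[C@H]1CC=C(C)CC1
A2 | alternative 1 | (1R,4R,5R)-4-iodo-4-methyl-6-oxabicyclo[3.2.1]octan-7-one | O=C1O[C@@H]2C[C@H]1CC[C@@]2(C)I
A3 | alternative 2 | diethyl (2S)-2-hydroxybutanedioate (diethyl L-malate) | CCOC(=O)C[C@H](O)C(=O)OCC
A4 | alternative 2 | ethyl (2R,4Z)-5-iodo-2-{(1S)-1-[(4-methoxyphenyl)methoxy]-2-oxoethyl}hex-4-enoate | O=C[C@@H](OCc1ccc(OC)cc1)[C@H](C(=O)OCC)C/C=C(/C)I
A5 | alternative 2 | ethyl (1R,5S,6S)-5-hydroxy-6-[(4-methoxyphenyl)methoxy]-4-methylcyclohex-3-ene-1-carboxylate | CCOC(=O)[C@@H]1CC=C(C)[C@H](O)[C@H]1OCc1ccc(OC)cc1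
A6 | alternative 3 | tert-butyl(dimethyl){[(1E)-2-methylbuta-1,3-dien-1-yl]oxy}silane | C=C/C(C)=C/O[Si](C)(C)C(C)(C)C
A7 | alternative 3 | ethyl (2E)-4-oxopent-2-enoate | CCOC(=O)/C=C/C(C)=O
A8 | alternative 3 | ethyl (1R,5S,6S)-6-acetyl-5-[(tert-butyldimethylsilyl)oxy]-4-methylcyclohex-3-ene-1-carboxylate | CCOC(=O)[C@@H]1CC=C(C)[C@@H](O[Si](C)(C)C(C)(C)C)[C@H]1C(C)=O
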